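Ring C of the flavanone is cut across C3–C4 and O1–C2, which divides the target into a salicylaldehyde (ring A carrying O1 on C8a and the future C4 as aldehyde carbon on C4a) and a terminal aryl alkyne (ring B with C2 and C3). The key step exploits this ortho relationship of O1 and C4 on ring A: the phenoxide steers rhodium into the aldehyde C–H bond for alkyne hydroacylation (C3–C4), and the same oxygen then closes ring C by a catalyst-controlled oxa-Michael addition (O1–C2) that sets C2, the only stereocentre, as S. Each partner is made in one step from a commercial trimethoxyarene.

Key step: step 3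

Assumption: flavanone numbering (O1, C2, C3, C4, C4a, C8a) is used throughout, the target is the (2S) enantiomer, and the quinidine-derived thiourea is assumed to deliver the (2S) product; should the sense of induction be the reverse, the quinine-derived pseudo-enantiomer is used with no other change.

Step 1
Reactants: 1 3,4,5-trimethoxyphenol
Product: 3 2-hydroxy-4,5,6-trimethoxybenzaldehyde, via salicyl alcohol 2 (not isolated)
Conditions: MgCl2, Et3N, (CH2O)n, MeCN, reflux; 1 M HCl work-up
Reagents that add atoms: paraformaldehyde (reacts as formaldehyde), C=O
Why: Magnesium-mediated ortho-formylation of a phenol: the magnesium phenoxide of 1 is hydroxymethylated next to oxygen through a chelate to give 2, which is oxidised to the aldehyde by Oppenauer-type hydride transfer to a second formaldehyde; the two ortho positions of 1 are equivalent and the para position is blocked, so only one regioisomer can form.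

Step 2
Reactants: 4 3,4,5-trimethoxybenzaldehyde
Product: 5 5-ethynyl-1,2,3-trimethoxybenzene
Conditions: dimethyl (1-diazo-2-oxopropyl)phosphonate, K2CO3, MeOH, 0 °C to rt
Reagents that add atoms: dimethyl (1-diazo-2-oxopropyl)phosphonate (Ohira–Bestmann reagent), COP(=O)(OC)C(=[N+]=[N-])C(C)=O
Why: Ohira–Bestmann variant of the Seyferth–Gilbert homologation: methoxide deacetylates the reagent, the resulting diazomethylphosphonate anion adds to the aldehyde, and Horner–Wadsworth–Emmons-type elimination, loss of N2 and a 1,2-hydrogen shift should give the terminal alkyne under conditions that leave the aryl methyl ethers untouched.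

Step 3
Reactants: 3 2-hydroxy-4,5,6-trimethoxybenzaldehyde; 5 5-ethynyl-1,2,3-trimethoxybenzene
Product: 7 (2S)-5,6,7-trimethoxy-2-(3,4,5-trimethoxyphenyl)chroman-4-one, via chalcone 6 (not isolated)
Conditions: [RhCl(cod)]2 (2.5 mol%), 1,1'-bis(diphenylphosphino)ferrocene (dppf, 5 mol%), Na2CO3 (5 mol%), PhMe, 90 °C; then 0 °C, 9-amino-9-deoxy-epi-quinidine-derived 3,5-bis(trifluoromethyl)phenyl thiourea (15 mol%), 0 °C to rt
Reagents that add atoms: none
Why: The phenoxide of 3 binds monovalent rhodium, which inserts into the neighbouring aldehyde C–H bond to give a chelated acyl hydride of trivalent rhodium; syn hydrometallation of 5 with rhodium on the unsubstituted terminus and C–C reductive elimination form C3–C4 and release (E)-chalcone 6. The closest known reaction types are the chelation-assisted hydroacylation of alkynes by salicylaldehydes, also run in tandem with oxa-Michael closure to chroman-4-ones, and the amine–thiourea-catalysed cyclisation of 2'-hydroxychalcones to flavanones. Ring C closes by a 6-endo-trig oxa-Michael addition of the phenol oxygen to the β-carbon of the enone, which forms O1–C2. C2 is set in this closure by the chiral catalyst: the thiourea hydrogen-bonds to the enone carbonyl while the quinuclidine nitrogen acts as general base on the phenol, so that oxygen is delivered to one enantiotopic face of the β-carbon. The step needs linear regioselectivity in the alkyne insertion and little uncatalysed ring closure during the hot stage; the first is secured by the terminal alkyne with its bulky aryl group, the second by the low, poorly soluble carbonate loading. The 6'-methoxy group of 6 (C5–OMe of 7) twists the aroyl group and should make closure thermodynamically favourable, so that ring opening does not erode the configuration.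

Compound list
1 | 3,4,5-trimethoxyphenol | COc1cc(O)cc(OC)c1OC | starting material
2 | 2-(hydroxymethyl)-3,4,5-trimethoxyphenol (salicyl alcohol, formed as its magnesium salt) | COc1cc(O)c(CO)c(OC)c1OC | intermediate (not isolated)
3 | 2-hydroxy-4,5,6-trimethoxybenzaldehyde | COc1cc(O)c(C=O)c(OC)c1OC | intermediate
4 | 3,4,5-trimethoxybenzaldehyde | COc1cc(C=O)cc(OC)c1OC | starting material
5 | 5-ethynyl-1,2,3-trimethoxybenzene | C#Cc1cc(OC)c(OC)c(OC)c1 | intermediate
6 | (E)-1-(2-hydroxy-4,5,6-trimethoxyphenyl)-3-(3,4,5-trimethoxyphenyl)prop-2-en-1-one (chalcone) | COc1cc(O)c(C(=O)/C=C/c2cc(OC)c(OC)c(OC)c2)c(OC)c1OC | intermediate (not isolated)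
7 | (2S)-5,6,7-trimethoxy-2-(3,4,5-trimethoxyphenyl)chroman-4-one | COc1cc([C@@H]2CC(=O)c3c(cc(OC)c(OC)c3OC)O2)cc(OC)c1OC | target

Total step count: 3. Longest linear sequence: 2 steps (step 1 then step 3, or step 2 then step 3).

Steps most likely to fail

Step 3 is the most likely to fail, through poor facial selectivity in the ring closure. Part of chalcone 6 may close without the chiral catalyst during the hot hydroacylation stage, and reversible ring opening of 7 under the amine catalyst may lower the enantiomeric purity further. The fallback sets out from 3 and 5 and gives up catalyst control in the closure. The hydroacylation is run as in step 3 and the ring is closed in the same flask with CsF, which should give racemic 5,6,7-trimethoxy-2-(3,4,5-trimethoxyphenyl)chroman-4-one F1 with both ring bonds still formed in one operation. Kinetic resolution by asymmetric transfer hydrogenation with [Cp*RhCl((R,R)-TsDPEN)], HCO2H/Et3N, EtOAc, rt, stopped near half conversion, should then reduce the (2R) ketone to (2R,4R)-5,6,7-trimethoxy-2-(3,4,5-trimethoxyphenyl)chroman-4-ol F2. The unreacted (2S) ketone is separated by chromatography, and the route is rejoined at 7. The matched pairing ((R,R) catalyst with the 2R ketone, giving the cis alcohol) is a prediction and would have to be confirmed.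

Step 1 is the second risk, through over-reaction of the very electron-rich ring (a second hydroxymethylation or diarylmethane formation) or incomplete oxidation of 2. The fallback sets out from 1 and replaces the electrophilic formylation by directed ortho-metallation. MOMCl and iPr2NEt in CH2Cl2 should give 1,2,3-trimethoxy-5-(methoxymethoxy)benzene F3. Lithiation with n-BuLi in THF at 0 °C, at the position flanked by the two directing oxygens, followed by DMF should give 2,3,4-trimethoxy-6-(methoxymethoxy)benzaldehyde F4. HCl in MeOH removes the acetal, and the route is rejoined at 3.

Step 2 is the third risk, through sluggish addition of the phosphonate anion to the electron-rich aldehyde and hence incomplete conversion. The fallback sets out from 4 and uses the Corey–Fuchs sequence. CBr4 and PPh3 in CH2Cl2 at 0 °C should give 5-(2,2-dibromovinyl)-1,2,3-trimethoxybenzene F5. n-BuLi (2.2 equiv) in THF at −78 °C followed by water should then give the alkyne by Fritsch–Buttenberg–Wiechell rearrangement, and the route is rejoined at 5.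

Further compounds
F1 | step 3 | racemic 5,6,7-trimethoxy-2-(3,4,5-trimethoxyphenyl)chroman-4-one | COc1cc(C2CC(=O)c3c(cc(OC)c(OC)c3OC)O2)cc(OC)c1OC
F2 | step 3 | (2R,4R)-5,6,7-trimethoxy-2-(3,4,5-trimethoxyphenyl)chroman-4-ol | COc1cc([C@H]2C[C@@H](O)c3c(cc(OC)c(OC)c3OC)O2)cc(OC)c1OC
F3 | step 1 | 1,2,3-trimethoxy-5-(methoxymethoxy)benzene | COCOc1cc(OC)c(OC)c(OC)c1
F4 | step 1 | 2,3,4-trimethoxy-6-(methoxymethoxy)benzaldehyde | COCOc1cc(OC)c(OC)c(OC)c1C=O
F5 | step 2 | 5-(2,2-dibromovinyl)-1,2,3-trimethoxybenzene | COc1cc(C=C(Br)Br)cc(OC)c1OC
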